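**Retrosynthetic overview**
1. C3–O ester bond: target 16 ⇒ trans-alcohol 8 + (2Z)-2-(acetoxymethyl)but-2-enoic acid 14 (from crotonaldehyde via (Z)-2-iodobut-2-en-1-ol; the alkene geometry is fixed at the α-iodination).
2. Dihydrofuran ring ⇒ cut O1–C7a and C2–C3: a [3+2] annulation of 5-acetyl-2-fluoro-4-methoxybenzaldehyde 4 (C3, C3a, C7a) with methacrolein gem-diacetate 5 (C2, O1, isopropenyl) by Ir-catalysed enantioselective anti-(α-acetoxy)allylation, then deacetylation/SNAr in the same flask.
3. Enabling feature: the acetyl group on C5 is para to C7a, so a fluoride on C7a is SNAr-active; O1 and the C3 oxygen are vicinal, so the ring is a masked anti-1,2-diol in which only the C2 oxygen can reach C7a (five-membered ring; the C3 oxygen would need a four-membered one).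
4. Aldehyde 4 ⇐ 2-fluoro-4-methoxybenzaldehyde 1 by C5 bromination and Stille acetylation.
5. Ring order: benzene ring bought (1) → dihydrofuran ring (step 3) → esterification (step 8).

Key step: step 3

Assumption: the (R)-SEGPHOS iridium catalyst is taken to attack the aldehyde face that leads to the (1S,2R)-adduct; if the sense of induction is the opposite, (S)-SEGPHOS is used and nothing else changes.

**Step 1**
Reactants: 1 2-fluoro-4-methoxybenzaldehyde
Product: 2 5-bromo-2-fluoro-4-methoxybenzaldehyde
Conditions: Br2 (1.05 equiv), AcOH, 25 °C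
Reagents that add atoms: bromine, BrBr
Why: Electrophilic aromatic bromination should go to C5, which is ortho to the methoxy group, para to fluorine and meta to the formyl group, whereas the other activated position (C3) is flanked by two substituents.

**Step 2**
Reactants: 2 5-bromo-2-fluoro-4-methoxybenzaldehyde
Product: 4 5-acetyl-2-fluoro-4-methoxybenzaldehyde, via enol ether 3 (not isolated)
Conditions: tributyl(1-ethoxyvinyl)stannane, PdCl2(PPh3)2 (5 mol %), toluene, 100 °C; then 1 M HCl, THF, 25 °C
Reagents that add atoms: tributyl(1-ethoxyvinyl)stannane, CCCC[Sn](CCCC)(CCCC)C(=C)OCC; water, O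
Why: Stille coupling of the aryl bromide with the acetyl-anion equivalent gives enol ether 3, which dilute acid should hydrolyse to the methyl ketone while the aldehyde and the C–F bond stay untouched.

**Step 3**
Reactants: 4 5-acetyl-2-fluoro-4-methoxybenzaldehyde; 5 2-methylprop-2-ene-1,1-diyl diacetate
Product: 8 1-[(2R,3S)-3-hydroxy-6-methoxy-2-(prop-1-en-2-yl)-2,3-dihydro-1-benzofuran-5-yl]ethan-1-one, via anti-hydroxy acetate 6 (not isolated), via anti-diol 7 (not isolated)
Conditions: (R)-SEGPHOS π-allyl-iridium C,O-benzoate catalyst [from [Ir(cod)Cl]2, (R)-SEGPHOS, 4-cyano-3-nitrobenzoic acid, allyl acetate] (5 mol %), K3PO4 (1 equiv), i-PrOH (2 equiv), THF, 60 °C; then, same flask, Cs2CO3 (3 equiv), MeOH (10 equiv), DMSO, 50 °C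
Reagents that add atoms: none
Why: Mechanism: the cyclometalated iridium(I) complex ionises one acetate of 5 to an α-acetoxy-2-methyl-π-allyl iridium species whose syn/anti isomers equilibrate (so the prochiral gem-diacetate is funnelled through one reactive (E)-σ-allyl), this nucleophilic allyl adds to the aldehyde of 4 through a closed chair transition state to form C2–C3 (6, turnover by hydride from isopropanol), and after methanolysis (or 1,2-acetyl shift) the C2 alkoxide of 7 attacks the fluorine-bearing carbon and expels fluoride via a Meisenheimer adduct to form O1–C7a. Closest known reaction types: iridium-catalysed transfer-hydrogenative anti-(α-acyloxy)allylation of aryl aldehydes with allylic gem-dicarboxylates, and intramolecular SNAr etherification of 4-fluoroacetophenones. The dihydrofuran ring closes 5-exo-trig at an aromatic carbon. C3 is set by the chiral bisphosphine on iridium (aldehyde face), C2 is set relative to C3 by the (E)-geometry of the σ-allyl in the chair (anti), and the SNAr touches neither centre, so the anti-diol becomes the trans ring. The step needs aldehyde-over-ketone chemoselectivity, which the much more electrophilic formyl group should secure, and regioselective closure, secured because the C3 oxygen could only form a four-membered ring while the C5 acetyl group para to fluorine activates exactly C7a.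

**Step 4**
Reactants: 9 (E)-but-2-enal (crotonaldehyde)
Product: 10 (Z)-2-iodobut-2-enal
Conditions: I2 (1.5 equiv), K2CO3 (1.2 equiv), DMAP (0.2 equiv), THF/H2O 1:1, 25 °C
Reagents that add atoms: iodine, II
Why: Amine-catalysed α-iodination of an enal (Baylis–Hillman-type addition of DMAP, iodination of the enolate, E1cB loss of DMAP) should give the thermodynamically preferred (Z)-iodoenal, in which iodine is cis and the formyl group trans to the methyl group.

**Step 5**
Reactants: 10 (Z)-2-iodobut-2-enal
Product: 11 (Z)-2-iodobut-2-en-1-ol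
Conditions: NaBH4, MeOH, 0 °C
Reagents that add atoms: none
Why: Borohydride 1,2-reduction of the enal leaves the vinyl iodide and the alkene geometry untouched.

**Step 6**
Reactants: 11 (Z)-2-iodobut-2-en-1-ol
Product: 13 (2Z)-2-(hydroxymethyl)but-2-enoic acid, via dilithio alkoxide 12 (not isolated)
Conditions: n-BuLi (1.0 equiv), Et2O, −78 °C; t-BuLi (2.1 equiv), −78 °C; CO2 (g), −78 → 0 °C; then 1 M HCl
Reagents that add atoms: carbon dioxide, O=C=O
Why: O-deprotonation followed by iodine–lithium exchange gives a configurationally stable vinyllithium that is carboxylated with retention, so the carboxyl group ends up cis to the methyl group.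

**Step 7**
Reactants: 13 (2Z)-2-(hydroxymethyl)but-2-enoic acid
Product: 14 (2Z)-2-[(acetyloxy)methyl]but-2-enoic acid
Conditions: Ac2O (1.5 equiv), pyridine, CH2Cl2, 0 → 25 °C; then H2O
Reagents that add atoms: acetic anhydride, CC(=O)OC(C)=O
Why: O-acetylation of the primary alcohol with acetic anhydride/pyridine, the aqueous work-up hydrolysing any mixed anhydride back to the free acid.

**Step 8**
Reactants: 14 (2Z)-2-[(acetyloxy)methyl]but-2-enoic acid; 8 1-[(2R,3S)-3-hydroxy-6-methoxy-2-(prop-1-en-2-yl)-2,3-dihydro-1-benzofuran-5-yl]ethan-1-one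
Product: 16 (2R,3S)-5-acetyl-6-methoxy-2-(prop-1-en-2-yl)-2,3-dihydro-1-benzofuran-3-yl (2Z)-2-[(acetyloxy)methyl]but-2-enoate (target), via acid chloride 15 (not isolated)
Conditions: 14, 1-chloro-N,N,2-trimethylprop-1-en-1-amine (Ghosez's reagent, 1.1 equiv), CH2Cl2, 0 → 25 °C; then 8, pyridine (3 equiv), CH2Cl2, 0 → 25 °C
Reagents that add atoms: none
Why: Neutral acid chloride formation followed by pyridine-mediated O-acylation of the secondary alcohol avoids the acids and nucleophilic catalysts that isomerise (Z)-2-substituted but-2-enoates, and the acylation touches neither C2 nor C3.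

**Compound list**
1 | 2-fluoro-4-methoxybenzaldehyde | COc1ccc(C=O)c(F)c1 | starting material
2 | 5-bromo-2-fluoro-4-methoxybenzaldehyde | COc1cc(F)c(C=O)cc1Br | intermediate
3 | 5-(1-ethoxyethenyl)-2-fluoro-4-methoxybenzaldehyde | CCOC(=C)c1cc(C=O)c(F)cc1OC | intermediate
4 | 5-acetyl-2-fluoro-4-methoxybenzaldehyde | CC(=O)c1cc(C=O)c(F)cc1OC | intermediate
5 | 2-methylprop-2-ene-1,1-diyl diacetate (methacrolein gem-diacetate) | CC(=O)OC(OC(C)=O)C(C)=C | starting material
6 | (1S,2R)-1-(5-acetyl-2-fluoro-4-methoxyphenyl)-1-hydroxy-3-methylbut-3-en-2-yl acetate | C=C(C)[C@@H](OC(C)=O)[C@@H](O)c1cc(C(C)=O)c(OC)cc1F | intermediate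
7 | 1-{4-fluoro-5-[(1S,2R)-1,2-dihydroxy-3-methylbut-3-en-1-yl]-2-methoxyphenyl}ethan-1-one | C=C(C)[C@@H](O)[C@@H](O)c1cc(C(C)=O)c(OC)cc1F | intermediate
8 | 1-[(2R,3S)-3-hydroxy-6-methoxy-2-(prop-1-en-2-yl)-2,3-dihydro-1-benzofuran-5-yl]ethan-1-one | C=C(C)[C@H]1Oc2cc(OC)c(C(C)=O)cc2[C@@H]1O | intermediate
9 | (E)-but-2-enal (crotonaldehyde) | C/C=C/C=O | starting material
10 | (Z)-2-iodobut-2-enal | C/C=C(\I)C=O | intermediate
11 | (Z)-2-iodobut-2-en-1-ol | C/C=C(\I)CO | intermediate
12 | lithium 2-lithiobut-2-en-1-olate (lithium cis to the methyl group, geometry of 11 retained) | C/C=C(\[Li])CO[Li] | intermediate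
13 | (2Z)-2-(hydroxymethyl)but-2-enoic acid | C/C=C(\C(=O)O)CO | intermediate
14 | (2Z)-2-[(acetyloxy)methyl]but-2-enoic acid | C/C=C(\C(=O)O)COC(C)=O | intermediate
15 | (2Z)-2-[(acetyloxy)methyl]but-2-enoyl chloride | C/C=C(\C(Cl)=O)COC(C)=O | intermediate
16 | (2R,3S)-5-acetyl-6-methoxy-2-(prop-1-en-2-yl)-2,3-dihydro-1-benzofuran-3-yl (2Z)-2-[(acetyloxy)methyl]but-2-enoate | C=C(C)[C@H]1Oc2cc(OC)c(C(C)=O)cc2[C@@H]1OC(=O)/C(=C\C)COC(C)=O | target

**Totals**
Total step count: 8. Longest linear sequence: 5 steps (steps 4, 5, 6, 7, 8 from crotonaldehyde); the arene branch is 4 steps (1, 2, 3, 8).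

**Steps most likely to fail**

Step 3. Possible failure processes:
- Ionisation of the 2-substituted gem-diacetate may be slow, so that plain transfer hydrogenation of the aldehyde outruns C–C coupling.
- Isopropoxide may displace the doubly activated fluoride of 4 before the allylation.
- The 2-methyl group may lower the preference for the (E)-σ-allyl and erode anti-selectivity.
- Iridium may ionise the allylic aryl ether once the ring has closed.

Step 8. Possible failure processes: Z→E isomerisation of the enoyl unit through reversible conjugate addition to the activated acyl species; SN2′ loss of the allylic acetate; sluggish acylation of the hindered benzylic alcohol.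

Fallback (sets out from 13 and 8, returns at 16): 13 is bis-silylated (TBSCl, imidazole, DMF) to tert-butyldimethylsilyl (2Z)-2-{[(tert-butyldimethylsilyl)oxy]methyl}but-2-enoate F1. The silyl ester is cleaved (K2CO3, MeOH/THF/H2O) to (2Z)-2-{[(tert-butyldimethylsilyl)oxy]methyl}but-2-enoic acid F2. Yamaguchi activation (2,4,6-trichlorobenzoyl chloride, Et3N, toluene) gives the mixed anhydride F3, which should acylate 8 (toluene, 80 °C, no DMAP) to the silyl-protected ester F4. HF·pyridine/THF frees the primary alcohol to give the hydroxy ester F5, and Ac2O/pyridine acetylates it to 16. The acetate is thus introduced only after the ester bond exists.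

Step 6. Possible failure processes: protonation of the vinyllithium by incompletely deprotonated alcohol; poor solubility of the dianion; loss of alkene geometry if the temperature rises before carboxylation.

Fallback (sets out from 11, returns at 13): palladium-catalysed methoxycarbonylation of the vinyl iodide (PdCl2(PPh3)2, CO 1 atm, Et3N, MeOH, 50 °C) should give methyl (2Z)-2-(hydroxymethyl)but-2-enoate F6 with retention of geometry. Mild saponification (LiOH, THF/H2O, 0 °C; then dilute HCl) gives 13.

**Further compounds**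
F1 | step 8 | tert-butyldimethylsilyl (2Z)-2-{[(tert-butyldimethylsilyl)oxy]methyl}but-2-enoate | C/C=C(\C(=O)O[Si](C)(C)C(C)(C)C)CO[Si](C)(C)C(C)(C)C
F2 | step 8 | (2Z)-2-{[(tert-butyldimethylsilyl)oxy]methyl}but-2-enoic acid | C/C=C(\C(=O)O)CO[Si](C)(C)C(C)(C)C
F3 | step 8 | (2Z)-2-{[(tert-butyldimethylsilyl)oxy]methyl}but-2-enoic 2,4,6-trichlorobenzoic anhydride | C/C=C(\C(=O)OC(=O)c1c(Cl)cc(Cl)cc1Cl)CO[Si](C)(C)C(C)(C)C
F4 | step 8 | (2R,3S)-5-acetyl-6-methoxy-2-(prop-1-en-2-yl)-2,3-dihydro-1-benzofuran-3-yl (2Z)-2-{[(tert-butyldimethylsilyl)oxy]methyl}but-2-enoate | C=C(C)[C@H]1Oc2cc(OC)c(C(C)=O)cc2[C@@H]1OC(=O)/C(=C\C)CO[Si](C)(C)C(C)(C)C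
F5 | step 8 | (2R,3S)-5-acetyl-6-methoxy-2-(prop-1-en-2-yl)-2,3-dihydro-1-benzofuran-3-yl (2Z)-2-(hydroxymethyl)but-2-enoate | C=C(C)[C@H]1Oc2cc(OC)c(C(C)=O)cc2[C@@H]1OC(=O)/C(=C\C)CO
F6 | step 6 | methyl (2Z)-2-(hydroxymethyl)but-2-enoate | C/C=C(\C(=O)OC)CO
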